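**Plan**
- Cuts, in retrosynthetic order: the C15–O acyl bond and the exocyclic C11=C13 methylene; the ring olefin C10=C1; then C9–C10, C5–C6 and C6–C7 of the open chain.
- Enabling feature: on the carbocycle C7–C8–C9–C10–C1–C2–C3–C4–C5–C6, C14 sits on C10 trans to C2. With C14 as an ester, C10=C1 is therefore the E-enoate of a phosphonoacetate olefination and at the same time the ring-cis olefin of the ten-membered ring.
- Forward: the γ-lactone ring comes first (from D-glutamic acid). C6 is added to C7 by photochemical hydroxymethylation, C5–C1 by Negishi coupling at C5–C6, C10/C14 by alkylation at C9. The ten-membered ring then closes by C10=C1 olefination; the methylene lactone and the C15 ester come last.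
- Stereochemistry: C8 is the α-carbon of D-glutamic acid (retention on lactonisation). C7 is set trans by radical addition anti to the C8 substituent. The C4=C5 geometry comes from anti-carbomagnesiation of propargyl alcohol, the C10=C1 geometry from the ring-matched E-selective olefination.

Key step: step 14

Remark: germacrane locants (C7 = ring-fusion CH bearing C11, C8 = O–CH, C14 on C10, C15 on C4) are used for all intermediates. The C10 centre of the phosphonoacetates 20 and 21 is carried as both epimers because it becomes sp2 in step 14.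

**Step 1**
Reactants: 1 D-glutamic acid
Product: 2 (R)-5-oxotetrahydrofuran-2-carboxylic acid
Conditions: NaNO2, 2 M aq. HCl, 0 °C → rt
Reagents that add atoms: none
Why: Nitrous acid deamination proceeds through an α-lactone that the γ-carboxylate opens, so the γ-lactone forms with net retention (double inversion) at the future C8.

**Step 2**
Reactants: 2 (R)-5-oxotetrahydrofuran-2-carboxylic acid
Product: 3 (R)-5-(hydroxymethyl)dihydrofuran-2(3H)-one
Conditions: BH3·SMe2, THF, 0 °C → rt; MeOH quench
Reagents that add atoms: none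
Why: Chemoselective borane reduction, since a free carboxylic acid is reduced much faster than a lactone, gives the primary alcohol that becomes C9.

**Step 3**
Reactants: 3 (R)-5-(hydroxymethyl)dihydrofuran-2(3H)-one
Product: 4 (R)-5-[(tert-butyldimethylsilyloxy)methyl]dihydrofuran-2(3H)-one
Conditions: TBSCl, imidazole, DMF, rt
Reagents that add atoms: tert-butyldimethylsilyl chloride, CC(C)(C)[Si](C)(C)Cl
Why: Imidazole-promoted silylation of the primary alcohol masks C9–OH for the enolate, photochemical and organozinc steps.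

**Step 4**
Reactants: 4 (R)-5-[(tert-butyldimethylsilyloxy)methyl]dihydrofuran-2(3H)-one
Product: 6 (R)-5-[(tert-butyldimethylsilyloxy)methyl]furan-2(5H)-one, via α-phenylselanyl lactone 5 (not isolated)
Conditions: LDA, THF, −78 °C; PhSeBr, −78 °C; then AcOH, 30% aq. H2O2, 0 °C → rt
Reagents that add atoms: none
Why: α-Selenenylation of the lactone enolate followed by oxidation and selenoxide syn-elimination (Reich) should give the butenolide, the AcOH-buffered oxidation avoiding racemisation of the γ-centre through the dienolate.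

**Step 5**
Reactants: 6 (R)-5-[(tert-butyldimethylsilyloxy)methyl]furan-2(5H)-one
Product: 7 (4S,5R)-5-[(tert-butyldimethylsilyloxy)methyl]-4-(hydroxymethyl)dihydrofuran-2(3H)-one (trans)
Conditions: Ph2CO (0.2 equiv), degassed MeOH, hν (350 nm, Pyrex), rt
Reagents that add atoms: methanol, CO
Why: In this photosensitised radical conjugate addition, triplet benzophenone abstracts hydrogen from methanol and the hydroxymethyl radical adds to the butenolide β-carbon on the face opposite the C8 CH2OTBS group, which sets C7 trans to C8.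

**Step 6**
Reactants: 7 (4S,5R)-5-[(tert-butyldimethylsilyloxy)methyl]-4-(hydroxymethyl)dihydrofuran-2(3H)-one
Product: 8 (4R,5R)-5-[(tert-butyldimethylsilyloxy)methyl]-4-(iodomethyl)dihydrofuran-2(3H)-one
Conditions: I2, PPh3, imidazole, CH2Cl2, 0 °C → rt
Reagents that add atoms: iodine, II
Why: Appel-type iodination converts the unhindered primary C6 alcohol into the iodide by SN2 without touching the silyl ether or the lactone.

**Step 7**
Reactants: 9 prop-2-yn-1-ol; 10 2-(2-bromoethyl)-1,3-dioxolane
Product: 13 (Z)-2-[2-(1,3-dioxolan-2-yl)ethyl]-3-iodoprop-2-en-1-ol, via Grignard reagent 11 (not isolated), via alkenylmagnesium chelate 12 (not isolated)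
Conditions: Mg, THF, 25 °C (10 → 11, 2.5 equiv); 9, CuI (10 mol%), THF, −10 °C → rt; I2, THF, −78 → 0 °C
Reagents that add atoms: iodine, II
Why: Copper-catalysed anti-carbomagnesiation of the propargyl alkoxide puts the alkyl group on the internal carbon and magnesium on the terminal carbon cis to CH2O in a five-membered chelate, and iodinolysis with retention gives the Z-iodoalkene that fixes the C4=C5 geometry.

**Step 8**
Reactants: 13 (Z)-2-[2-(1,3-dioxolan-2-yl)ethyl]-3-iodoprop-2-en-1-ol
Product: 14 2-[(3Z)-4-iodo-3-{[(4-methoxybenzyl)oxy]methyl}but-3-en-1-yl]-1,3-dioxolane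
Conditions: NaH, PMBCl, Bu4NI (cat.), THF–DMF, 0 °C → rt
Reagents that add atoms: 4-methoxybenzyl chloride, COc1ccc(CCl)cc1
Why: Williamson etherification of the sodium alkoxide is safe here because the iodoalkene has no β-hydrogen for elimination and the acetal is base-stable.

**Step 9**
Reactants: 8 (4R,5R)-5-[(tert-butyldimethylsilyloxy)methyl]-4-(iodomethyl)dihydrofuran-2(3H)-one; 14 2-[(3Z)-4-iodo-3-{[(4-methoxybenzyl)oxy]methyl}but-3-en-1-yl]-1,3-dioxolane
Product: 16 (4R,5R)-5-[(tert-butyldimethylsilyloxy)methyl]-4-[(2Z)-5-(1,3-dioxolan-2-yl)-3-{[(4-methoxybenzyl)oxy]methyl}pent-2-en-1-yl]dihydrofuran-2(3H)-one, via alkylzinc iodide 15 (not isolated)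
Conditions: Zn dust (BrCH2CH2Br/TMSCl-activated), DMF, rt; then 14, PdCl2(dppf) (5 mol%), DMF–THF, rt → 40 °C
Reagents that add atoms: none
Why: Zinc inserts into the primary C6–I bond (no β-leaving group, lactone tolerated) and the alkylzinc iodide undergoes Negishi sp3–sp2 coupling with the alkenyl iodide with retention of geometry to form C5–C6, the bidentate dppf ligand disfavouring β-hydride elimination.

**Step 10**
Reactants: 16 the TBS-protected coupling product
Product: 17 (4R,5R)-5-(hydroxymethyl)-4-[(2Z)-5-(1,3-dioxolan-2-yl)-3-{[(4-methoxybenzyl)oxy]methyl}pent-2-en-1-yl]dihydrofuran-2(3H)-one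
Conditions: TBAF, AcOH, THF, 0 °C → rt
Reagents that add atoms: none
Why: Fluoride desilylation of the primary TBS ether is buffered with acetic acid to prevent alkoxide-mediated translactonisation, while the acetal and PMB ether are inert.

**Step 11**
Reactants: 17 the C9 alcohol
Product: 18 [(2R,3R)-3-[(2Z)-5-(1,3-dioxolan-2-yl)-3-{[(4-methoxybenzyl)oxy]methyl}pent-2-en-1-yl]-5-oxotetrahydrofuran-2-yl]methyl trifluoromethanesulfonate
Conditions: Tf2O, 2,6-lutidine, CH2Cl2, −78 °C; used at once
Reagents that add atoms: trifluoromethanesulfonic anhydride, O=S(=O)(OS(=O)(=O)C(F)(F)F)C(F)(F)F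
Why: O-Sulfonylation at −78 °C gives the triflate needed for substitution at the β-oxygenated, β-branched C9, lutidine scavenging TfOH so that the acetal and PMB ether survive.

**Step 12**
Reactants: 18 the C9 triflate; 19 allyl 2-(diethoxyphosphoryl)acetate
Product: 20 allyl 2-(diethoxyphosphoryl)-3-[(2S,3R)-3-[(2Z)-5-(1,3-dioxolan-2-yl)-3-{[(4-methoxybenzyl)oxy]methyl}pent-2-en-1-yl]-5-oxotetrahydrofuran-2-yl]propanoate (C10 epimers)
Conditions: 19 (3 equiv), NaH (2.8 equiv), THF–DMF, 0 °C; then 18, 0 °C → rt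
Reagents that add atoms: none
Why: SN2 C-alkylation of the soft sodium phosphonoacetate carbanion by the primary triflate forms C9–C10, excess nucleophile suppressing dialkylation and the weakly basic stabilised anion sparing the lactone.

**Step 13**
Reactants: 20 the phosphonoacetate acetal
Product: 21 allyl 2-(diethoxyphosphoryl)-3-[(2S,3R)-3-[(2Z)-3-{[(4-methoxybenzyl)oxy]methyl}-6-oxohex-2-en-1-yl]-5-oxotetrahydrofuran-2-yl]propanoate (C10 epimers)
Conditions: 1 M aq. HCl, THF, rt
Reagents that add atoms: water, O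
Why: Acid-catalysed acetal hydrolysis unmasks the C1 aldehyde under conditions that leave the PMB ether, allyl ester, phosphonate and lactone intact.

**Step 14**
Reactants: 21 the phosphonoacetate aldehyde
Product: 23 allyl (7R,8S,1(10)E,4Z)-15-[(4-methoxybenzyl)oxy]germacra-1(10),4-dien-12,8-olid-14-oate (trans-lactone fused to the ten-membered ring; CO2allyl on C10, CH2OPMB on C4; C10=C1 ring-cis, C4=C5 ring-trans), via lithium β-oxidophosphonate 22 (not isolated)
Conditions: LiCl (20 equiv), DBU (10 equiv), MeCN, ca. 1 mM, rt; 21 added by syringe pump over 12 h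
Reagents that add atoms: none
Why: LiCl/DBU deprotonates the lithium-chelated C10 phosphonoacetate, the carbanion adds to the C1 aldehyde, and the β-oxidophosphonate collapses through an oxaphosphetane with loss of diethyl phosphate to give C10=C1. This is an intramolecular Horner–Wadsworth–Emmons olefination under Masamune–Roush conditions, the reaction type used for macrocyclic enoates. The ten-membered carbocycle closes in the addition step in a 10-exo-trig mode, and syringe-pump addition at high dilution favours it over oligomerisation. No stereocentre is created: both C10 epimers converge, and the amine base is too weak to touch C7, C8 or the lactone α-position. The selectivity needed is the E-enoate (C14 ester trans to C2), which the reversible addition of an α-substituted stabilised phosphonate favours. It is also the ring-cis olefin, the low-strain geometry next to the ring-trans C4=C5 bond, so reagent preference and ring preference are matched.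

**Step 15**
Reactants: 23 the macrocyclic allyl enoate
Product: 24 (7R,8S,1(10)E,4Z)-15-[(4-methoxybenzyl)oxy]germacra-1(10),4-dien-12,8-olid-14-oic acid
Conditions: Pd(PPh3)4 (5 mol%), morpholine, THF, rt; pH 4 work-up
Reagents that add atoms: none
Why: In this Tsuji–Trost deallylation Pd(0) ionises the allyl ester to a π-allyl complex that morpholine captures, releasing the C14 acid under neutral conditions that spare the lactone and the PMB ether.

**Step 16**
Reactants: 24 the C14 acid
Product: 26 (7R,8S,1(10)E,4Z)-14-hydroxy-15-[(4-methoxybenzyl)oxy]germacra-1(10),4-dien-12,8-olide, via isobutyl mixed carbonic anhydride 25 (not isolated)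
Conditions: iBuOCOCl, N-methylmorpholine, THF, −15 °C; then NaBH4, H2O, −15 → 0 °C
Reagents that add atoms: none
Why: Activation as the mixed carbonic anhydride lets NaBH4 reduce the acid to the allylic alcohol at low temperature faster than it attacks the γ-lactone, and α-substitution of the enoate disfavours conjugate reduction.

**Step 17**
Reactants: 26 the C14 allylic alcohol
Product: 27 (7R,8S,1(10)E,4Z)-14-(tert-butyldimethylsilyloxy)-15-[(4-methoxybenzyl)oxy]germacra-1(10),4-dien-12,8-olide
Conditions: TBSCl, imidazole, CH2Cl2, rt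
Reagents that add atoms: tert-butyldimethylsilyl chloride, CC(C)(C)[Si](C)(C)Cl
Why: Standard silylation of the primary allylic alcohol removes the only acidic O–H before the lactone is enolised.

**Step 18**
Reactants: 27 the C14 silyl ether
Product: 30 (7R,8S,1(10)E,4Z)-14-(tert-butyldimethylsilyloxy)-15-[(4-methoxybenzyl)oxy]germacra-1(10),4,11(13)-trien-12,8-olide, via Mannich base 28 (not isolated), via trimethylammonium iodide 29 (not isolated)
Conditions: LDA, THF, −78 °C; CH2=NMe2+ I−, −78 °C → rt; MeI (excess), rt; sat. aq. NaHCO3, rt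
Reagents that add atoms: Eschenmoser's salt (N,N-dimethylmethyleneiminium iodide), C=[N+](C)C.[I-]
Why: The lactone lithium enolate is aminomethylated at C11 (Mannich reaction with Eschenmoser's salt), and quaternisation followed by mild-base β-elimination installs the exocyclic C11=C13 methylene, destroying the transient C11 stereocentre.

**Step 19**
Reactants: 30 the α-methylene lactone PMB ether
Product: 31 (7R,8S,1(10)E,4Z)-14-(tert-butyldimethylsilyloxy)-15-hydroxygermacra-1(10),4,11(13)-trien-12,8-olide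
Conditions: DDQ, CH2Cl2–pH 7 phosphate buffer, 0 °C
Reagents that add atoms: none
Why: Oxidative PMB cleavage, in which DDQ oxidises the electron-rich benzyl ether to an oxocarbenium ion that water hydrolyses, should leave the silyl ether, both trisubstituted olefins and the methylene lactone untouched under buffered conditions.

**Step 20**
Reactants: 32 2-hydroxy-2-methylpropanoic acid
Product: 34 2-methyl-2-[(triethylsilyl)oxy]propanoic acid, via triethylsilyl ester 33 (not isolated)
Conditions: TESCl (2.2 equiv), imidazole, DMF, 0 °C → rt; then THF–H2O, AcOH (cat.), 0 °C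
Reagents that add atoms: chlorotriethylsilane, CC[Si](Cl)(CC)CC
Why: Exhaustive silylation followed by selective hydrolysis of the far more labile silyl ester leaves the tertiary TES ether and gives the protected acid.

**Step 21**
Reactants: 31 the C15 alcohol; 34 2-methyl-2-[(triethylsilyl)oxy]propanoic acid
Product: 36 (7R,8S,1(10)E,4Z)-14-(tert-butyldimethylsilyloxy)-15-{2-methyl-2-[(triethylsilyl)oxy]propanoyloxy}germacra-1(10),4,11(13)-trien-12,8-olide, via Yamaguchi mixed anhydride 35 (not isolated)
Conditions: 2,4,6-Cl3C6H2COCl, Et3N, THF, rt; then 31, DMAP, toluene, rt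
Reagents that add atoms: none
Why: In this Yamaguchi esterification the hindered acid is activated as the trichlorobenzoyl mixed anhydride and DMAP transfers the acyl group to the primary C15 alcohol, the silyl ether on the tertiary hydroxyl preventing self-acylation.

**Step 22**
Reactants: 36 the bis-silyl ester
Product: 37 target, [(7R,8S,1(10)E,4Z)-14-hydroxy-12-oxo-germacra-1(10),4,11(13)-trien-12,8-olid-15-yl] 2-hydroxy-2-methylpropanoate
Conditions: HF·pyridine, pyridine, THF, 0 °C → rt
Reagents that add atoms: none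
Why: Fluoride desilylation with pyridine-buffered HF should cleave the primary TBS ether and the tertiary TES ether in one operation without opening either ester or adding to the methylene lactone.

**Compound list**
1 | D-glutamic acid | N[C@H](CCC(=O)O)C(=O)O | starting material
2 | (R)-5-oxotetrahydrofuran-2-carboxylic acid | OC(=O)[C@H]1CCC(=O)O1 | intermediate
3 | (R)-5-(hydroxymethyl)dihydrofuran-2(3H)-one | OC[C@H]1CCC(=O)O1 | intermediate
4 | (R)-5-[(tert-butyldimethylsilyloxy)methyl]dihydrofuran-2(3H)-one | CC(C)(C)[Si](C)(C)OC[C@H]1CCC(=O)O1 | intermediate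
5 | (5R)-5-[(tert-butyldimethylsilyloxy)methyl]-3-(phenylselanyl)dihydrofuran-2(3H)-one, C3 epimers (formed in the flask) | CC(C)(C)[Si](C)(C)OC[C@H]1CC([Se]c2ccccc2)C(=O)O1 | intermediate
6 | (R)-5-[(tert-butyldimethylsilyloxy)methyl]furan-2(5H)-one | CC(C)(C)[Si](C)(C)OC[C@H]1C=CC(=O)O1 | intermediate
7 | (4S,5R)-5-[(tert-butyldimethylsilyloxy)methyl]-4-(hydroxymethyl)dihydrofuran-2(3H)-one | OC[C@@H]1CC(=O)O[C@H]1CO[Si](C)(C)C(C)(C)C | intermediate
8 | (4R,5R)-5-[(tert-butyldimethylsilyloxy)methyl]-4-(iodomethyl)dihydrofuran-2(3H)-one | IC[C@@H]1CC(=O)O[C@H]1CO[Si](C)(C)C(C)(C)C | intermediate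
9 | prop-2-yn-1-ol | C#CCO | starting material
10 | 2-(2-bromoethyl)-1,3-dioxolane | BrCCC1OCCO1 | starting material
11 | [2-(1,3-dioxolan-2-yl)ethyl]magnesium bromide (formed in the flask) | Br[Mg]CCC1OCCO1 | intermediate
12 | 4-[2-(1,3-dioxolan-2-yl)ethyl]-2,5-dihydro-1,2-oxamagnesole, cyclic alkenylmagnesium alkoxide with Mg cis to CH2O (formed in the flask) | [Mg]1OCC(CCC2OCCO2)=C1 | intermediate
13 | (Z)-2-[2-(1,3-dioxolan-2-yl)ethyl]-3-iodoprop-2-en-1-ol | OC/C(CCC1OCCO1)=C\I | intermediate
14 | 2-[(3Z)-4-iodo-3-{[(4-methoxybenzyl)oxy]methyl}but-3-en-1-yl]-1,3-dioxolane | COc1ccc(COC/C(CCC2OCCO2)=C\I)cc1 | intermediate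
15 | {[(2R,3R)-2-[(tert-butyldimethylsilyloxy)methyl]-5-oxotetrahydrofuran-3-yl]methyl}zinc iodide (formed in the flask) | I[Zn]C[C@@H]1CC(=O)O[C@H]1CO[Si](C)(C)C(C)(C)C | intermediate
16 | (4R,5R)-5-[(tert-butyldimethylsilyloxy)methyl]-4-[(2Z)-5-(1,3-dioxolan-2-yl)-3-{[(4-methoxybenzyl)oxy]methyl}pent-2-en-1-yl]dihydrofuran-2(3H)-one | COc1ccc(COC/C(CCC2OCCO2)=C\C[C@@H]3CC(=O)O[C@H]3CO[Si](C)(C)C(C)(C)C)cc1 | intermediate
17 | (4R,5R)-5-(hydroxymethyl)-4-[(2Z)-5-(1,3-dioxolan-2-yl)-3-{[(4-methoxybenzyl)oxy]methyl}pent-2-en-1-yl]dihydrofuran-2(3H)-one | COc1ccc(COC/C(CCC2OCCO2)=C\C[C@@H]3CC(=O)O[C@H]3CO)cc1 | intermediate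
18 | [(2R,3R)-3-[(2Z)-5-(1,3-dioxolan-2-yl)-3-{[(4-methoxybenzyl)oxy]methyl}pent-2-en-1-yl]-5-oxotetrahydrofuran-2-yl]methyl trifluoromethanesulfonate | COc1ccc(COC/C(CCC2OCCO2)=C\C[C@@H]3CC(=O)O[C@H]3COS(=O)(=O)C(F)(F)F)cc1 | intermediate
19 | allyl 2-(diethoxyphosphoryl)acetate | C=CCOC(=O)CP(=O)(OCC)OCC | starting material
20 | allyl 2-(diethoxyphosphoryl)-3-[(2S,3R)-3-[(2Z)-5-(1,3-dioxolan-2-yl)-3-{[(4-methoxybenzyl)oxy]methyl}pent-2-en-1-yl]-5-oxotetrahydrofuran-2-yl]propanoate, C10 epimers | COc1ccc(COC/C(CCC2OCCO2)=C\C[C@@H]3CC(=O)O[C@H]3CC(C(=O)OCC=C)P(=O)(OCC)OCC)cc1 | intermediate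
21 | allyl 2-(diethoxyphosphoryl)-3-[(2S,3R)-3-[(2Z)-3-{[(4-methoxybenzyl)oxy]methyl}-6-oxohex-2-en-1-yl]-5-oxotetrahydrofuran-2-yl]propanoate, C10 epimers | O=CCC/C(COCc1ccc(OC)cc1)=C/C[C@@H]1CC(=O)O[C@H]1CC(C(=O)OCC=C)P(=O)(OCC)OCC | intermediate
22 | lithium alkoxide of the ring-closed adduct: ten-membered ring with C1–O−, C10 bearing CO2allyl and P(O)(OEt)2, trans-lactone at C7/C8 (formed in the flask) | [Li+].[O-]C1CC/C(COCc2ccc(OC)cc2)=C/C[C@@H]3CC(=O)O[C@H]3CC1(C(=O)OCC=C)P(=O)(OCC)OCC | intermediate
23 | allyl (7R,8S,1(10)E,4Z)-15-[(4-methoxybenzyl)oxy]germacra-1(10),4-dien-12,8-olid-14-oate | C=CCOC(=O)/C1=C/CC/C(COCc3ccc(OC)cc3)=C/C[C@@H]2CC(=O)O[C@H]2C1 | intermediate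
24 | (7R,8S,1(10)E,4Z)-15-[(4-methoxybenzyl)oxy]germacra-1(10),4-dien-12,8-olid-14-oic acid | OC(=O)/C1=C/CC/C(COCc3ccc(OC)cc3)=C/C[C@@H]2CC(=O)O[C@H]2C1 | intermediate
25 | isobutyl carbonic mixed anhydride of acid 24 (formed in the flask) | CC(C)COC(=O)OC(=O)/C1=C/CC/C(COCc3ccc(OC)cc3)=C/C[C@@H]2CC(=O)O[C@H]2C1 | intermediate
26 | (7R,8S,1(10)E,4Z)-14-hydroxy-15-[(4-methoxybenzyl)oxy]germacra-1(10),4-dien-12,8-olide | OC/C1=C/CC/C(COCc3ccc(OC)cc3)=C/C[C@@H]2CC(=O)O[C@H]2C1 | intermediate
27 | (7R,8S,1(10)E,4Z)-14-(tert-butyldimethylsilyloxy)-15-[(4-methoxybenzyl)oxy]germacra-1(10),4-dien-12,8-olide | CC(C)(C)[Si](C)(C)OC/C1=C/CC/C(COCc3ccc(OC)cc3)=C/C[C@@H]2CC(=O)O[C@H]2C1 | intermediate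
28 | 11-[(dimethylamino)methyl] derivative of 27, C11 epimers (formed in the flask) | CN(C)CC1C(=O)O[C@H]2C/C(CO[Si](C)(C)C(C)(C)C)=C\CC/C(COCc3ccc(OC)cc3)=C/C[C@H]12 | intermediate
29 | 11-[(trimethylammonio)methyl] iodide of 27, C11 epimers (formed in the flask) | C[N+](C)(C)CC1C(=O)O[C@H]2C/C(CO[Si](C)(C)C(C)(C)C)=C\CC/C(COCc3ccc(OC)cc3)=C/C[C@H]12.[I-] | intermediate
30 | (7R,8S,1(10)E,4Z)-14-(tert-butyldimethylsilyloxy)-15-[(4-methoxybenzyl)oxy]germacra-1(10),4,11(13)-trien-12,8-olide | C=C1C(=O)O[C@H]2C/C(CO[Si](C)(C)C(C)(C)C)=C\CC/C(COCc3ccc(OC)cc3)=C/C[C@H]12 | intermediate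
31 | (7R,8S,1(10)E,4Z)-14-(tert-butyldimethylsilyloxy)-15-hydroxygermacra-1(10),4,11(13)-trien-12,8-olide | C=C1C(=O)O[C@H]2C/C(CO[Si](C)(C)C(C)(C)C)=C\CC/C(CO)=C/C[C@H]12 | intermediate
32 | 2-hydroxy-2-methylpropanoic acid | CC(C)(O)C(=O)O | starting material
33 | triethylsilyl 2-methyl-2-[(triethylsilyl)oxy]propanoate (formed in the flask) | CC[Si](CC)(CC)OC(C)(C)C(=O)O[Si](CC)(CC)CC | intermediate
34 | 2-methyl-2-[(triethylsilyl)oxy]propanoic acid | CC[Si](CC)(CC)OC(C)(C)C(=O)O | intermediate
35 | 2-methyl-2-[(triethylsilyl)oxy]propanoic 2,4,6-trichlorobenzoic anhydride (formed in the flask) | CC[Si](CC)(CC)OC(C)(C)C(=O)OC(=O)c1c(Cl)cc(Cl)cc1Cl | intermediate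
36 | (7R,8S,1(10)E,4Z)-14-(tert-butyldimethylsilyloxy)-15-{2-methyl-2-[(triethylsilyl)oxy]propanoyloxy}germacra-1(10),4,11(13)-trien-12,8-olide | C=C1C(=O)O[C@H]2C/C(CO[Si](C)(C)C(C)(C)C)=C\CC/C(COC(=O)C(C)(C)O[Si](CC)(CC)CC)=C/C[C@H]12 | intermediate
37 | CNP0194188.1, (7R,8S,1(10)E,4Z)-14-hydroxy-15-(2-hydroxy-2-methylpropanoyloxy)germacra-1(10),4,11(13)-trien-12,8-olide | C=C1C(=O)O[C@H]2C/C(CO)=C\CC/C(COC(=O)C(C)(C)O)=C/C[C@H]12 | target

**Step count**
Total: 22 steps. Longest linear sequence: 19 steps from D-glutamic acid (steps 1–6, 9–19, 21, 22). Steps 7 and 8 make the iodoalkene, step 20 the protected acid.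

**Steps most likely to fail**

1. Step 14 (macrocyclisation). Intermolecular olefination may outrun the ten-membered closure and give cyclic dimers and oligomers, or the amine base may enolise the C1 aldehyde and cause self-condensation. The fallback is an intramolecular Wittig reaction under neutral, salt-free conditions. It sets out from triflate 18, which should alkylate the stabilised ylide allyl (triphenylphosphoranylidene)acetate at carbon to give the acetal phosphonium triflate F1. Aqueous HCl in THF frees the C1 aldehyde and gives the aldehyde phosphonium triflate F2. Slow addition of F2 to Et3N in toluene at 80 °C and ≤1 mM generates the ester-stabilised ylide F3, which closes onto the aldehyde with E selectivity and returns to the route at 23.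

2. Step 12 (C9–C10 alkylation). Substitution at the β-oxygenated, β-branched C9 may be slow enough that elimination towards the enol lactone, O-alkylation or double alkylation of the phosphonoacetate take over. The fallback replaces alkylation by condensation and conjugate reduction. It sets out from alcohol 17: Dess–Martin oxidation gives the C9 aldehyde F4 (the trans arrangement at C7/C8 is the thermodynamic one should C8 epimerise). Knoevenagel condensation with 19 (piperidine, AcOH, toluene, 4 Å sieves) gives the alkylidenephosphonoacetate F5 as an E/Z mixture. Conjugate reduction with NaBH4 in EtOH at 0 °C gives 20, where the route is rejoined.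

3. Step 9 (Negishi coupling). Zinc insertion may be sluggish, or the alkylzinc may be lost to protodezincation and β-hydride elimination, so that reduced lactone and alkene by-products dominate over cross-coupling. The fallback reverses the polarity and uses copper catalysis. From alcohol 7, Tf2O/2,6-lutidine gives the C6 triflate F6. Iodide 14 undergoes iodine–magnesium exchange with iPrMgCl·LiCl (THF, −20 °C, assisted by the cis CH2OPMB group) to the alkenylmagnesium chloride F7. CuBr·SMe2-catalysed coupling of F7 with F6 at −78 → −40 °C, where the lactone carbonyl is not attacked, gives 16 with retention of the olefin geometry.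

**Further compounds**
F1 | step 14 | [1-(allyloxycarbonyl)-2-{(2S,3R)-3-[(2Z)-5-(1,3-dioxolan-2-yl)-3-{[(4-methoxybenzyl)oxy]methyl}pent-2-en-1-yl]-5-oxotetrahydrofuran-2-yl}ethyl]triphenylphosphonium triflate | COc1ccc(COC/C(CCC2OCCO2)=C\C[C@@H]3CC(=O)O[C@H]3CC(C(=O)OCC=C)[P+](c4ccccc4)(c5ccccc5)c6ccccc6)cc1.[O-]S(=O)(=O)C(F)(F)F
F2 | step 14 | the corresponding C1 aldehyde phosphonium triflate | O=CCC/C(COCc1ccc(OC)cc1)=C/C[C@@H]2CC(=O)O[C@H]2CC(C(=O)OCC=C)[P+](c3ccccc3)(c4ccccc4)c5ccccc5.[O-]S(=O)(=O)C(F)(F)F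
F3 | step 14 | the corresponding ester-stabilised triphenylphosphorane | O=CCC/C(COCc1ccc(OC)cc1)=C/C[C@@H]2CC(=O)O[C@H]2CC(C(=O)OCC=C)=P(c3ccccc3)(c4ccccc4)c5ccccc5
F4 | step 12 | (2R,3R)-3-[(2Z)-5-(1,3-dioxolan-2-yl)-3-{[(4-methoxybenzyl)oxy]methyl}pent-2-en-1-yl]-5-oxotetrahydrofuran-2-carbaldehyde | COc1ccc(COC/C(CCC2OCCO2)=C\C[C@@H]3CC(=O)O[C@H]3C=O)cc1
F5 | step 12 | allyl 2-(diethoxyphosphoryl)-3-[(2R,3R)-3-[(2Z)-5-(1,3-dioxolan-2-yl)-3-{[(4-methoxybenzyl)oxy]methyl}pent-2-en-1-yl]-5-oxotetrahydrofuran-2-yl]prop-2-enoate, E/Z mixture | COc1ccc(COC/C(CCC2OCCO2)=C\C[C@@H]3CC(=O)O[C@H]3C=C(C(=O)OCC=C)P(=O)(OCC)OCC)cc1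
F6 | step 9 | [(2R,3S)-2-[(tert-butyldimethylsilyloxy)methyl]-5-oxotetrahydrofuran-3-yl]methyl trifluoromethanesulfonate | FC(F)(F)S(=O)(=O)OC[C@@H]1CC(=O)O[C@H]1CO[Si](C)(C)C(C)(C)C
F7 | step 9 | [(1Z)-4-(1,3-dioxolan-2-yl)-2-{[(4-methoxybenzyl)oxy]methyl}but-1-en-1-yl]magnesium chloride | COc1ccc(COC/C(CCC2OCCO2)=C\[Mg]Cl)cc1
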